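**Retrosynthetic overview**
1. Target ⇐ oxidation of a C4 carbinol; side-chain oxirane ⇐ late Shi epoxidation of a prenyl group; the two angelates ⇐ Yamaguchi acylations (C1 first, C8 later).
2. Prenyl group and C8 carbinol ⇐ cross-metathesis and catalytic asymmetric allylboration of an α-methylene aldehyde, itself made from an isopropenyl group (ene chlorination, N-oxide oxidation).
3. Ring oxirane ⇐ epoxidation directed by the C1 hydroxyl; C1 carbinol ⇐ ketoreductase reduction of the C1 enone.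
4. C5 oxygen ⇐ enolate hydroxylation anti to C6; C6 stereocentre ⇐ Rh/BINAP-catalysed 1,4-addition of an isopropenylborate to the quinone monoketal of 4-methoxy-2-methylphenol.
5. Ring order: carbocycle (taken over from the arene, step 1) → ring oxirane C2–C3 (step 9) → side-chain oxirane C10–C11 (step 16).

**Conventions and one assumption.** Names from compound 12 on use the target (bisabolane) numbering: ring C1–C6, C6 carries the side chain C7(=C14H2)–C8–C9–C10–C11(C12)(C13), and the methyl on C3 is C15. The ring is drawn with C1→C2→…→C6 running clockwise; α = behind the plane, β = in front. Angeloyl = (Z)-2-methylbut-2-enoyl. Assumption: the C4 carbinol centre made in step 5 and destroyed in step 18 is drawn as the expected 4α epimer (trans to the C5 acetate).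

**Step 1**
Reactants: 1 4-methoxy-2-methylphenol
Product: 2 4,4-dimethoxy-2-methylcyclohexa-2,5-dien-1-one
Conditions: PhI(OAc)2 (1.1 equiv), MeOH, 0 °C
Reagents that add atoms: methanol, CO
Why: Oxidative dearomatisation of a para-alkoxyphenol with the hypervalent iodine diacetate, the cation being trapped at C4 by methanol, gives the quinone monoketal in which the future C4 ketone is free and the future C1 carbonyl is masked; no stereocentre is formed.

**Step 2**
Reactants: 2 4,4-dimethoxy-2-methylcyclohexa-2,5-dien-1-one; 3 potassium trifluoro(prop-1-en-2-yl)borate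
Product: 4 (5R)-4,4-dimethoxy-2-methyl-5-(prop-1-en-2-yl)cyclohex-2-en-1-one
Conditions: [Rh(cod)2]BF4 (3 mol%), (R)-2,2'-bis(diphenylphosphino)-1,1'-binaphthyl (3.3 mol%), Et3N (1.5 equiv), PhMe/H2O (5:1), 25 °C
Reagents that add atoms: none
Why: Hayashi–Miyaura rhodium-catalysed asymmetric 1,4-addition, in which the alkenylrhodium species adds only to the unsubstituted enone arm (the α-methyl enone is far less reactive) and the (R)-bisphosphine blocks one enone face, so the isopropenyl group enters target C6 on the α-face (R) as the first stereocentre.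

**Step 3**
Reactants: 4 (5R)-4,4-dimethoxy-2-methyl-5-(prop-1-en-2-yl)cyclohex-2-en-1-one
Product: 6 (5S,6S)-6-hydroxy-4,4-dimethoxy-2-methyl-5-(prop-1-en-2-yl)cyclohex-2-en-1-one, via potassium dienolate 5 (not isolated)
Conditions: KN(SiMe3)2 (1.1 equiv), THF, −78 °C; then 3-phenyl-2-(phenylsulfonyl)oxaziridine (1.3 equiv), −78 °C; AcOH quench
Reagents that add atoms: 3-phenyl-2-(phenylsulfonyl)oxaziridine, O=S(=O)(c1ccccc1)N1OC1c1ccccc1
Why: Davis enolate hydroxylation, in which kinetic deprotonation can occur only at the α'-methylene (the γ-carbon is the ketal) and oxygen is transferred to the enolate face opposite the neighbouring isopropenyl group, setting the target C5 carbinol β (trans to C6).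

**Step 4**
Reactants: 6 (5S,6S)-6-hydroxy-4,4-dimethoxy-2-methyl-5-(prop-1-en-2-yl)cyclohex-2-en-1-one
Product: 7 (1S,6S)-5,5-dimethoxy-3-methyl-2-oxo-6-(prop-1-en-2-yl)cyclohex-3-en-1-yl acetate
Conditions: Ac2O, pyridine, 4-(dimethylamino)pyridine (5 mol%), CH2Cl2, 0 °C
Reagents that add atoms: acetic anhydride, CC(=O)OC(C)=O
Why: Nucleophile-catalysed O-acylation of the secondary α-hydroxy ketone installs the acetate of the target with retention at C5.

**Step 5**
Reactants: 7 (1S,6S)-5,5-dimethoxy-3-methyl-2-oxo-6-(prop-1-en-2-yl)cyclohex-3-en-1-yl acetate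
Product: 8 (1S,2S,6S)-2-hydroxy-5,5-dimethoxy-3-methyl-6-(prop-1-en-2-yl)cyclohex-3-en-1-yl acetate
Conditions: NaBH4, CeCl3·7H2O, MeOH, −78 °C
Reagents that add atoms: none
Why: Luche reduction gives clean 1,2-reduction of the enone without acetate cleavage, axial hydride attack giving the 4α alcohol trans to the acetate; this centre only masks the C4 ketone, which must not coexist with a free C1 ketone because an ene-1,4-dione would aromatise.

**Step 6**
Reactants: 8 (1S,2S,6S)-2-hydroxy-5,5-dimethoxy-3-methyl-6-(prop-1-en-2-yl)cyclohex-3-en-1-yl acetate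
Product: 9 (1S,2S,6S)-5,5-dimethoxy-3-methyl-6-(prop-1-en-2-yl)-2-[(triethylsilyl)oxy]cyclohex-3-en-1-yl acetate
Conditions: Et3SiCl, imidazole, DMF, 0 °C → rt
Reagents that add atoms: chlorotriethylsilane, CC[Si](Cl)(CC)CC
Why: Imidazole-promoted silyl ether formation protects the C4 hydroxyl orthogonally to the acetate and the ketal without touching any stereocentre.

**Step 7**
Reactants: 9 (1S,2S,6S)-5,5-dimethoxy-3-methyl-6-(prop-1-en-2-yl)-2-[(triethylsilyl)oxy]cyclohex-3-en-1-yl acetate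
Product: 10 (1S,2S,6S)-3-methyl-5-oxo-6-(prop-1-en-2-yl)-2-[(triethylsilyl)oxy]cyclohex-3-en-1-yl acetate
Conditions: pyridinium p-toluenesulfonate (10 mol%), acetone/H2O (20:1), 0 °C → rt; used at once
Reagents that add atoms: water, O
Why: Acid-catalysed hydrolysis of what is now an ordinary allylic dimethyl ketal is fast under conditions that spare the silyl ether and acetate, and it releases the C1 enone without base that would epimerise C6, shift the isopropenyl alkene into conjugation or eliminate the β-acetate.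

**Step 8**
Reactants: 10 (1S,2S,6S)-3-methyl-5-oxo-6-(prop-1-en-2-yl)-2-[(triethylsilyl)oxy]cyclohex-3-en-1-yl acetate
Product: 11 (1S,2S,5R,6R)-5-hydroxy-3-methyl-6-(prop-1-en-2-yl)-2-[(triethylsilyl)oxy]cyclohex-3-en-1-yl acetate
Conditions: ketoreductase (NADPH-dependent, (R)-selective panel enzyme, esterase-free lyophilisate), NADP+ (1 mol%), i-PrOH (10% v/v), KH2PO4/K2HPO4 buffer (0.1 M, pH 6.8), MgSO4 (2 mM), DMSO (5% v/v), 28 °C
Reagents that add atoms: none
Why: Enzymatic carbonyl reduction by a ketoreductase with isopropanol-coupled cofactor recycling, in which the active site rather than the substrate fixes hydride delivery to the Si (β) face of C1 to give the 1α (R) allylic alcohol cis to the C6 substituent, in a neutral medium that the elimination-prone β-acetoxy, β,γ-unsaturated ketone tolerates.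

**Step 9**
Reactants: 11 (1S,2S,5R,6R)-5-hydroxy-3-methyl-6-(prop-1-en-2-yl)-2-[(triethylsilyl)oxy]cyclohex-3-en-1-yl acetate
Product: 12 5β-acetoxy-2α,3α-epoxy-1α-hydroxy-6α-isopropenyl-3β-methyl-4α-(triethylsilyloxy)cyclohexane
Conditions: VO(acac)2 (5 mol%), t-BuOOH (1.5 equiv, decane), CH2Cl2, 0 °C → rt
Reagents that add atoms: tert-butyl hydroperoxide, CC(C)(C)OO
Why: Hydroxyl-directed vanadium-catalysed epoxidation, in which the vanadate ester of the pseudoaxial 1α-hydroxyl delivers oxygen to the same (α) face of the allylic C2=C3 bond and so sets C2 and C3, while the merely homoallylic 1,1-disubstituted alkene reacts much more slowly.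

**Step 10**
Reactants: 12 5β-acetoxy-2α,3α-epoxy-1α-hydroxy-6α-isopropenyl-3β-methyl-4α-(triethylsilyloxy)cyclohexane
Product: 13 5β-acetoxy-1α-angeloyloxy-2α,3α-epoxy-6α-isopropenyl-3β-methyl-4α-(triethylsilyloxy)cyclohexane
Conditions: angelic acid (3 equiv), 2,4,6-trichlorobenzoyl chloride (3 equiv), Et3N (6 equiv), PhMe, rt, 2 h; then 12, 75 °C
Reagents that add atoms: angelic acid, C/C=C(/C)C(=O)O
Why: Yamaguchi esterification through the mixed anhydride acylates the hindered secondary alcohol with retention at C1 and, run without a nucleophilic amine catalyst, keeps the Z geometry from isomerising to the tiglate.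

**Step 11**
Reactants: 13 5β-acetoxy-1α-angeloyloxy-2α,3α-epoxy-6α-isopropenyl-3β-methyl-4α-(triethylsilyloxy)cyclohexane
Product: 14 5β-acetoxy-1α-angeloyloxy-6α-(3-chloroprop-1-en-2-yl)-2α,3α-epoxy-3β-methyl-4α-(triethylsilyloxy)cyclohexane
Conditions: NaOCl (aq., 1.3 equiv), CeCl3·7H2O (1.5 equiv), CH2Cl2/H2O, 0 °C
Reagents that add atoms: sodium hypochlorite, [Na+].[O-]Cl
Why: Ene-type allylic chlorination by hypochlorous acid attacks only the electron-rich 1,1-disubstituted alkene (the angelate alkene is electron-poor), putting chlorine on the terminal carbon with loss of a methyl proton so that the exocyclic methylene is regenerated; no stereocentre is affected.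

**Step 12**
Reactants: 14 5β-acetoxy-1α-angeloyloxy-6α-(3-chloroprop-1-en-2-yl)-2α,3α-epoxy-3β-methyl-4α-(triethylsilyloxy)cyclohexane
Product: 15 5β-acetoxy-1α-angeloyloxy-2α,3α-epoxy-3β-methyl-6α-(3-oxoprop-1-en-2-yl)-4α-(triethylsilyloxy)cyclohexane
Conditions: N-methylmorpholine N-oxide (4 equiv), NaI (20 mol%), 4 Å MS, MeCN, rt → 40 °C
Reagents that add atoms: N-methylmorpholine N-oxide, C[N+]1([O-])CCOCC1
Why: Ganem-type N-oxide oxidation, in which the allylic halide (iodide formed in situ by Finkelstein exchange) is O-alkylated by the amine oxide and the alkoxyammonium salt collapses to the conjugated aldehyde under near-neutral conditions that the esters, oxirane and silyl ether survive.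

**Step 13**
Reactants: 15 5β-acetoxy-1α-angeloyloxy-2α,3α-epoxy-3β-methyl-6α-(3-oxoprop-1-en-2-yl)-4α-(triethylsilyloxy)cyclohexane; 16 2-allyl-4,4,5,5-tetramethyl-1,3,2-dioxaborolane
Product: 18 5β-acetoxy-1α-angeloyloxy-2α,3α-epoxy-6α-[(3R)-3-hydroxyhexa-1,5-dien-2-yl]-3β-methyl-4α-(triethylsilyloxy)cyclohexane, via O-pinacolboryl ether 17 (not isolated)
Conditions: (R)-3,3'-bis(2,4,6-triisopropylphenyl)-1,1'-binaphthyl-2,2'-diyl hydrogen phosphate (5 mol%), PhMe, −30 °C; aq. NaHCO3 work-up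
Reagents that add atoms: none
Why: Chiral phosphoric acid-catalysed allylboration through a closed chair transition state in which the acid activates the boronate and shields one aldehyde face, so allyl adds to the Re face and the C8 carbinol is formed R under catalyst control, independent of the distant ring centres.

**Step 14**
Reactants: 18 5β-acetoxy-1α-angeloyloxy-2α,3α-epoxy-6α-[(3R)-3-hydroxyhexa-1,5-dien-2-yl]-3β-methyl-4α-(triethylsilyloxy)cyclohexane; 19 2-methylbut-2-ene
Product: 20 (8R)-5β-acetoxy-1α-angeloyloxy-2α,3α-epoxy-4α-(triethylsilyloxy)bisabola-7(14),10-dien-8-ol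
Conditions: second-generation Hoveyda–Grubbs catalyst RuCl2(H2IMes)(=CH-C6H4-2-OiPr) (5 mol%), 2-methylbut-2-ene/CH2Cl2 (1:1), 40 °C, sealed tube
Reagents that add atoms: none
Why: Olefin cross-metathesis with excess 2-methylbut-2-ene turns only the monosubstituted vinyl group into the prenyl alkene, the 1,1-disubstituted methylene and the conjugated angelate alkene being inert, and no stereocentre is touched.

**Step 15**
Reactants: 20 (8R)-5β-acetoxy-1α-angeloyloxy-2α,3α-epoxy-4α-(triethylsilyloxy)bisabola-7(14),10-dien-8-ol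
Product: 21 (8R)-5β-acetoxy-1α,8-bis(angeloyloxy)-2α,3α-epoxy-4α-(triethylsilyloxy)bisabola-7(14),10-diene
Conditions: angelic acid (3 equiv), 2,4,6-trichlorobenzoyl chloride (3 equiv), Et3N (6 equiv), PhMe, rt, 2 h; then 20, 75 °C
Reagents that add atoms: angelic acid, C/C=C(/C)C(=O)O
Why: Yamaguchi esterification of the unhindered secondary allylic alcohol proceeds with retention at C8 and without Z-to-E isomerisation of the acyl group.

**Step 16**
Reactants: 21 (8R)-5β-acetoxy-1α,8-bis(angeloyloxy)-2α,3α-epoxy-4α-(triethylsilyloxy)bisabola-7(14),10-diene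
Product: 22 (8R,10S)-5β-acetoxy-1α,8-bis(angeloyloxy)-2α,3α:10,11-diepoxy-4α-(triethylsilyloxy)bisabol-7(14)-ene
Conditions: 1,2:4,5-di-O-isopropylidene-β-L-erythro-2,3-hexodiulo-2,6-pyranose (L-fructose-derived Shi ketone, 30 mol%), KHSO5 (as 2KHSO5·KHSO4·K2SO4, 1.4 equiv), K2CO3, Bu4NHSO4, MeCN/CH2(OMe)2/aq. Na2B4O7–Na2H2EDTA buffer, 0 °C
Reagents that add atoms: potassium peroxymonosulfate, [K+].[O-]S(=O)(=O)OO
Why: Shi asymmetric epoxidation, in which the chiral dioxirane transfers oxygen through a spiro transition state to one face of the electron-rich trisubstituted prenyl alkene to give the 10S oxirane under catalyst control, while the deactivated 1,1-disubstituted alkene and the electron-poor angelate alkenes do not react.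

**Step 17**
Reactants: 22 (8R,10S)-5β-acetoxy-1α,8-bis(angeloyloxy)-2α,3α:10,11-diepoxy-4α-(triethylsilyloxy)bisabol-7(14)-ene
Product: 23 (8R,10S)-5β-acetoxy-1α,8-bis(angeloyloxy)-2α,3α:10,11-diepoxybisabol-7(14)-en-4α-ol
Conditions: Et3N·3HF (5 equiv), THF/MeCN, 0 °C → rt
Reagents that add atoms: none
Why: Fluoride-mediated desilylation with the nearly neutral amine–hydrogen fluoride complex removes the secondary triethylsilyl ether without acid opening of the trisubstituted oxirane or base-induced acetate migration from O5 to O4.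

**Step 18**
Reactants: 23 (8R,10S)-5β-acetoxy-1α,8-bis(angeloyloxy)-2α,3α:10,11-diepoxybisabol-7(14)-en-4α-ol
Product: 24 (8R,10S)-5β-acetoxy-1α,8-bis(angeloyloxy)-2α,3α:10,11-diepoxybisabol-7(14)-en-4-one
Conditions: Dess–Martin periodinane (1.5 equiv), NaHCO3, CH2Cl2, 0 °C → rt
Reagents that add atoms: none
Why: Dess–Martin oxidation of the last free secondary alcohol gives the C4 ketone under buffered, non-basic conditions, so the α-acetoxy centre C5 and both oxiranes are preserved.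

**Compound list**
1 | 4-methoxy-2-methylphenol | COc1ccc(O)c(C)c1 | starting material
2 | 4,4-dimethoxy-2-methylcyclohexa-2,5-dien-1-one | COC1(OC)C=CC(=O)C(C)=C1 | intermediate
3 | potassium trifluoro(prop-1-en-2-yl)borate | [K+].C=C(C)[B-](F)(F)F | starting material
4 | (5R)-4,4-dimethoxy-2-methyl-5-(prop-1-en-2-yl)cyclohex-2-en-1-one | C=C(C)[C@@H]1C(OC)(OC)C=C(C)C(=O)C1 | intermediate
5 | potassium (3R)-4,4-dimethoxy-6-methyl-3-(prop-1-en-2-yl)cyclohexa-1,5-dien-1-olate | [K+].C=C(C)[C@@H]1C(OC)(OC)C=C(C)C([O-])=C1 | intermediate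
6 | (5S,6S)-6-hydroxy-4,4-dimethoxy-2-methyl-5-(prop-1-en-2-yl)cyclohex-2-en-1-one | C=C(C)[C@@H]1C(OC)(OC)C=C(C)C(=O)[C@H]1O | intermediate
7 | (1S,6S)-5,5-dimethoxy-3-methyl-2-oxo-6-(prop-1-en-2-yl)cyclohex-3-en-1-yl acetate | C=C(C)[C@@H]1C(OC)(OC)C=C(C)C(=O)[C@H]1OC(C)=O | intermediate
8 | (1S,2S,6S)-2-hydroxy-5,5-dimethoxy-3-methyl-6-(prop-1-en-2-yl)cyclohex-3-en-1-yl acetate | C=C(C)[C@@H]1C(OC)(OC)C=C(C)[C@H](O)[C@H]1OC(C)=O | intermediate
9 | (1S,2S,6S)-5,5-dimethoxy-3-methyl-6-(prop-1-en-2-yl)-2-[(triethylsilyl)oxy]cyclohex-3-en-1-yl acetate | C=C(C)[C@@H]1C(OC)(OC)C=C(C)[C@H](O[Si](CC)(CC)CC)[C@H]1OC(C)=O | intermediate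
10 | (1S,2S,6S)-3-methyl-5-oxo-6-(prop-1-en-2-yl)-2-[(triethylsilyl)oxy]cyclohex-3-en-1-yl acetate | C=C(C)[C@@H]1C(=O)C=C(C)[C@H](O[Si](CC)(CC)CC)[C@H]1OC(C)=O | intermediate
11 | (1S,2S,5R,6R)-5-hydroxy-3-methyl-6-(prop-1-en-2-yl)-2-[(triethylsilyl)oxy]cyclohex-3-en-1-yl acetate | C=C(C)[C@@H]1[C@H](O)C=C(C)[C@H](O[Si](CC)(CC)CC)[C@H]1OC(C)=O | intermediate
12 | 5β-acetoxy-2α,3α-epoxy-1α-hydroxy-6α-isopropenyl-3β-methyl-4α-(triethylsilyloxy)cyclohexane | C=C(C)[C@@H]1[C@H](O)[C@@H]2O[C@]2(C)[C@H](O[Si](CC)(CC)CC)[C@H]1OC(C)=O | intermediate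
13 | 5β-acetoxy-1α-angeloyloxy-2α,3α-epoxy-6α-isopropenyl-3β-methyl-4α-(triethylsilyloxy)cyclohexane | C=C(C)[C@@H]1[C@H](OC(=O)/C(C)=C\C)[C@@H]2O[C@]2(C)[C@H](O[Si](CC)(CC)CC)[C@H]1OC(C)=O | intermediate
14 | 5β-acetoxy-1α-angeloyloxy-6α-(3-chloroprop-1-en-2-yl)-2α,3α-epoxy-3β-methyl-4α-(triethylsilyloxy)cyclohexane | C=C(CCl)[C@@H]1[C@H](OC(=O)/C(C)=C\C)[C@@H]2O[C@]2(C)[C@H](O[Si](CC)(CC)CC)[C@H]1OC(C)=O | intermediate
15 | 5β-acetoxy-1α-angeloyloxy-2α,3α-epoxy-3β-methyl-6α-(3-oxoprop-1-en-2-yl)-4α-(triethylsilyloxy)cyclohexane | C=C(C=O)[C@@H]1[C@H](OC(=O)/C(C)=C\C)[C@@H]2O[C@]2(C)[C@H](O[Si](CC)(CC)CC)[C@H]1OC(C)=O | intermediate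
16 | 2-allyl-4,4,5,5-tetramethyl-1,3,2-dioxaborolane | C=CCB1OC(C)(C)C(C)(C)O1 | starting material
17 | O-(4,4,5,5-tetramethyl-1,3,2-dioxaborolan-2-yl) ether of 18 | C=C([C@@H]1[C@H](OC(=O)/C(C)=C\C)[C@@H]2O[C@]2(C)[C@H](O[Si](CC)(CC)CC)[C@H]1OC(C)=O)[C@@H](CC=C)OB3OC(C)(C)C(C)(C)O3 | intermediate
18 | 5β-acetoxy-1α-angeloyloxy-2α,3α-epoxy-6α-[(3R)-3-hydroxyhexa-1,5-dien-2-yl]-3β-methyl-4α-(triethylsilyloxy)cyclohexane | C=C([C@@H]1[C@H](OC(=O)/C(C)=C\C)[C@@H]2O[C@]2(C)[C@H](O[Si](CC)(CC)CC)[C@H]1OC(C)=O)[C@@H](CC=C)O | intermediate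
19 | 2-methylbut-2-ene | CC=C(C)C | starting material
20 | (8R)-5β-acetoxy-1α-angeloyloxy-2α,3α-epoxy-4α-(triethylsilyloxy)bisabola-7(14),10-dien-8-ol | C=C([C@@H]1[C@H](OC(=O)/C(C)=C\C)[C@@H]2O[C@]2(C)[C@H](O[Si](CC)(CC)CC)[C@H]1OC(C)=O)[C@@H](CC=C(C)C)O | intermediate
21 | (8R)-5β-acetoxy-1α,8-bis(angeloyloxy)-2α,3α-epoxy-4α-(triethylsilyloxy)bisabola-7(14),10-diene | C=C([C@@H]1[C@H](OC(=O)/C(C)=C\C)[C@@H]2O[C@]2(C)[C@H](O[Si](CC)(CC)CC)[C@H]1OC(C)=O)[C@@H](CC=C(C)C)OC(=O)/C(C)=C\C | intermediate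
22 | (8R,10S)-5β-acetoxy-1α,8-bis(angeloyloxy)-2α,3α:10,11-diepoxy-4α-(triethylsilyloxy)bisabol-7(14)-ene | C=C([C@@H]1[C@H](OC(=O)/C(C)=C\C)[C@@H]2O[C@]2(C)[C@H](O[Si](CC)(CC)CC)[C@H]1OC(C)=O)[C@@H](C[C@@H]1OC1(C)C)OC(=O)/C(C)=C\C | intermediate
23 | (8R,10S)-5β-acetoxy-1α,8-bis(angeloyloxy)-2α,3α:10,11-diepoxybisabol-7(14)-en-4α-ol | C=C([C@@H]1[C@H](OC(=O)/C(C)=C\C)[C@@H]2O[C@]2(C)[C@H](O)[C@H]1OC(C)=O)[C@@H](C[C@@H]1OC1(C)C)OC(=O)/C(C)=C\C | intermediate
24 | (8R,10S)-5β-acetoxy-1α,8-bis(angeloyloxy)-2α,3α:10,11-diepoxybisabol-7(14)-en-4-one (CNP0407453.2) | C=C([C@@H]1[C@H](OC(=O)/C(C)=C\C)[C@@H]2O[C@]2(C)C(=O)[C@H]1OC(C)=O)[C@@H](C[C@@H]1OC1(C)C)OC(=O)/C(C)=C\C | target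

**Totals**
Total step count: 18. Longest linear sequence: 18 steps (1 → 24).

**Three steps most likely to fail, each with a fallback**

Step 8 (enzymatic reduction of the sensitive enone 10). If no ketoreductase gives useful conversion or face selectivity, the order of ring events is inverted, setting out from 8. The free 4α-hydroxyl of 8 directs a VO(acac)2/t-BuOOH epoxidation of C2=C3 to the α-face, giving 5β-acetoxy-2α,3α-epoxy-4α-hydroxy-6α-isopropenyl-1,1-dimethoxy-3β-methylcyclohexane F1. Silylation (Et3SiCl, imidazole, DMF) gives its 4-O-triethylsilyl ether F2. Ketal hydrolysis (oxalic acid on wet SiO2, CH2Cl2) gives 5β-acetoxy-2α,3α-epoxy-6α-isopropenyl-3β-methyl-4α-(triethylsilyloxy)cyclohexan-1-one F3. NaBH4 (MeOH, −40 °C) then attacks C1 from the β-face, anti to the oxirane oxygen, to give the cis-epoxy alcohol, and the route is rejoined at 12. This fallback needs the 4α configuration assumed for 8.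

Step 10 (angeloylation of the hindered pseudoaxial C1 hydroxyl). If Yamaguchi acylation of 12 is too slow or gives tiglate, the Z-enoate is built on the molecule instead. Compound 12 is acylated with 2-[bis(2,2,2-trifluoroethoxy)phosphoryl]propanoic acid (1-ethyl-3-(3-dimethylaminopropyl)carbodiimide hydrochloride, 4-(dimethylamino)pyridine, CH2Cl2) to give the 1-O-{2-[bis(2,2,2-trifluoroethoxy)phosphoryl]propanoyl} ester of 12 F4. A Still–Gennari olefination (KN(SiMe3)2, 18-crown-6, acetaldehyde, THF, −78 °C) then forms the (Z)-2-methylbut-2-enoate directly, coming back to the route at 13.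

Step 12 (N-oxide oxidation of allylic chloride 14). If substitution is sluggish or the C5 acetate eliminates, the aldehyde is reached without the chloride, setting out from 13. SeO2 (cat.)/t-BuOOH with salicylic acid (cat.) in CH2Cl2 hydroxylates the isopropenyl methyl to give 5β-acetoxy-1α-angeloyloxy-2α,3α-epoxy-6α-(3-hydroxyprop-1-en-2-yl)-3β-methyl-4α-(triethylsilyloxy)cyclohexane F5. Oxidation with MnO2 (CH2Cl2, rt) then gives the enal, coming back to the route at 15.

**Further compounds**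
F1 | step 8 | 5β-acetoxy-2α,3α-epoxy-4α-hydroxy-6α-isopropenyl-1,1-dimethoxy-3β-methylcyclohexane | C=C(C)[C@@H]1C(OC)(OC)[C@@H]2O[C@]2(C)[C@H](O)[C@H]1OC(C)=O
F2 | step 8 | 4-O-triethylsilyl ether of F1 | C=C(C)[C@@H]1C(OC)(OC)[C@@H]2O[C@]2(C)[C@H](O[Si](CC)(CC)CC)[C@H]1OC(C)=O
F3 | step 8 | 5β-acetoxy-2α,3α-epoxy-6α-isopropenyl-3β-methyl-4α-(triethylsilyloxy)cyclohexan-1-one | C=C(C)[C@@H]1C(=O)[C@@H]2O[C@]2(C)[C@H](O[Si](CC)(CC)CC)[C@H]1OC(C)=O
F4 | step 10 | 1-O-{2-[bis(2,2,2-trifluoroethoxy)phosphoryl]propanoyl} ester of 12 (both epimers at the phosphonate α-carbon) | C=C(C)[C@@H]1[C@H](OC(=O)C(C)P(=O)(OCC(F)(F)F)OCC(F)(F)F)[C@@H]2O[C@]2(C)[C@H](O[Si](CC)(CC)CC)[C@H]1OC(C)=O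
F5 | step 12 | 5β-acetoxy-1α-angeloyloxy-2α,3α-epoxy-6α-(3-hydroxyprop-1-en-2-yl)-3β-methyl-4α-(triethylsilyloxy)cyclohexane | C=C(CO)[C@@H]1[C@H](OC(=O)/C(C)=C\C)[C@@H]2O[C@]2(C)[C@H](O[Si](CC)(CC)CC)[C@H]1OC(C)=O
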